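**Retrosynthetic overview**
1. Endgame: NaBH4 reduction of the free-phenolic dihydroflavonol 28 sets C4 of the lower unit, after hydrogenolysis of six benzyl ethers. Lower ring F is carried as a chromone and completed late by asymmetric aryl 1,4-addition (C2) and Rubottom oxidation (C3).
2. Upper C2/C3: anti addition of OH and H across C2=C3 of a 2,4-diaryl-4H-chromene (dioxirane epoxidation anti to the C4 aryl, then acetate-assisted ionic hydrogenation).
3. Key disconnection: upper ring C by a formal [4+2] annulation of chalcone 9 (O1=C2–C3=C4) with the ring-A synthon 15. C4–C4a comes from rhodium-catalysed asymmetric conjugate arylation and O1–C8a from enolate O-arylation, in one flask.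
4. Enabling feature: in the upper unit, O1–C2–C3–C4 of ring C is the O-enolate of a chalcone whose β-carbon C4 is the diarylmethine bearing ring D. Ring A needs its two new bonds at the adjacent carbons C4a and C8a beside the C8 oxygen, so a 2-bromo-3,4-dialkoxyphenylboronic acid (boron at C4a, bromine at C8a) acts as a regiodefined benzyne equivalent.
5. Ring order: D (gallacetophenone) → F as chromone → C2–C3–C4 chain with ring B (Heck) → ring C fused onto ring A (key step) → C2/C3 of ring C → ring F completed with ring E.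

Key step: step 9

Remark: flavan numbering is used for both units (upper: rings A, C, B; lower: rings D, F, E). Upper C4 keeps one geometry throughout; its descriptor is R in the benzylated compounds other than 16 and S in 16 and the free phenols 28 and 29 only because the CIP ranking of rings A and D changes.

**Route**

Step 1
Reactants: 1 1-(2,3,4-trihydroxyphenyl)ethanone (gallacetophenone)
Product: 2 1-[3,4-bis(benzyloxy)-2-hydroxyphenyl]ethanone
Conditions: BnBr (2.1 equiv), K2CO3 (2.2 equiv), acetone, 55 °C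
Reagents that add atoms: benzyl bromide BrCc1ccccc1
Why: Williamson etherification; the 2-hydroxyl is hydrogen-bonded to the acetyl carbonyl and should stay free, as the later chromone closure requires.

Step 2
Reactants: 2 1-[3,4-bis(benzyloxy)-2-hydroxyphenyl]ethanone
Product: 3 1-[3,4-bis(benzyloxy)-5-bromo-2-hydroxyphenyl]ethanone
Conditions: NBS (1.05 equiv), MeCN, 0 °C to rt
Reagents that add atoms: N-bromosuccinimide O=C1CCC(=O)N1Br
Why: Electrophilic aromatic bromination should go para to the free phenol (C5), the position activated by the hydroxyl and meta to the acetyl group.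

Step 3
Reactants: 3 1-[3,4-bis(benzyloxy)-5-bromo-2-hydroxyphenyl]ethanone
Product: 5 7,8-bis(benzyloxy)-6-bromo-4H-chromen-4-one, via enaminone 4 (not isolated)
Conditions: Me2NCH(OMe)2 (3 equiv), toluene, 100 °C; then conc. HCl, CH2Cl2, 40 °C
Reagents that add atoms: N,N-dimethylformamide dimethyl acetal COC(OC)N(C)C
Why: Enaminone formation and acid-induced cyclisation with loss of dimethylamine (chromone synthesis via an enaminone); the chromone is a base-stable placeholder for ring F.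

Step 4
Reactants: 6 1-[4-(benzyloxy)phenyl]ethanone
Product: 8 1-[4-(benzyloxy)phenyl]prop-2-en-1-one, via Mannich base 7 (not isolated)
Conditions: (CH2O)n (2 equiv), i-Pr2NH2+ CF3CO2− (1 equiv), CF3CO2H (10 mol%), THF, reflux; used at once with BHT
Reagents that add atoms: paraformaldehyde (formaldehyde) C=O
Why: Mannich reaction with the iminium ion formed in the flask, then β-elimination of the amine (ammonium-salt-mediated α-methylenation of an aryl methyl ketone).

Step 5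
Reactants: 5 7,8-bis(benzyloxy)-6-bromo-4H-chromen-4-one; 8 1-[4-(benzyloxy)phenyl]prop-2-en-1-one
Product: 9 7,8-bis(benzyloxy)-6-{(E)-3-[4-(benzyloxy)phenyl]-3-oxoprop-1-en-1-yl}-4H-chromen-4-one
Conditions: Pd(OAc)2 (5 mol%), n-Bu4NBr (1 equiv), NaHCO3 (2.5 equiv), DMF, 80 °C
Reagents that add atoms: none
Why: Mizoroki–Heck coupling under ligand-free Jeffery conditions should give the (E)-enone by syn insertion and syn β-hydride elimination, leaving the electron-poor chromone double bond untouched.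

Step 6
Reactants: 10 3-bromobenzene-1,2-diol
Product: 11 1,2-bis(benzyloxy)-3-bromobenzene
Conditions: BnBr (2.2 equiv), K2CO3 (2.5 equiv), DMF, rt
Reagents that add atoms: benzyl bromide BrCc1ccccc1
Why: Williamson etherification of both catechol hydroxyls.

Step 7
Reactants: 11 1,2-bis(benzyloxy)-3-bromobenzene
Product: 12 1,2-bis(benzyloxy)-3-bromo-4-iodobenzene
Conditions: NIS (1.1 equiv), CF3CO2H (0.3 equiv), MeCN, rt, dark
Reagents that add atoms: N-iodosuccinimide O=C1CCC(=O)N1I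
Why: Electrophilic aromatic iodination should go para to the unhindered, coplanar C1 benzyloxy group (the C2 benzyloxy group is twisted out of conjugation by its two neighbours), which places iodine next to bromine.

Step 8
Reactants: 12 1,2-bis(benzyloxy)-3-bromo-4-iodobenzene
Product: 15 [3,4-bis(benzyloxy)-2-bromophenyl]boronic acid, via arylmagnesium chloride 13 (not isolated), via trimethoxyborate 14 (not isolated)
Conditions: i-PrMgCl·LiCl (1.05 equiv), THF, −40 °C; B(OMe)3 (2 equiv), −40 to 0 °C; 1 M HCl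
Reagents that add atoms: trimethyl borate COB(OC)OC; water O
Why: Iodine–magnesium exchange (Knochel type) is selective for iodide over bromide and the ortho-bromoaryl Grignard reagent is stable at −40 °C; borate trapping and hydrolysis give the boronic acid.

Step 9
Reactants: 9 7,8-bis(benzyloxy)-6-{(E)-3-[4-(benzyloxy)phenyl]-3-oxoprop-1-en-1-yl}-4H-chromen-4-one; 15 [3,4-bis(benzyloxy)-2-bromophenyl]boronic acid
Product: 17 7,8-bis(benzyloxy)-6-{(4R)-7,8-bis(benzyloxy)-2-[4-(benzyloxy)phenyl]-4H-chromen-4-yl}-4H-chromen-4-one, via bromo ketone 16 (not isolated)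
Conditions: 15 (1.8 equiv), [RhCl(C2H4)2]2 (2.5 mol%), (S,S)-Ph-bod* [(1S,4S)-2,5-diphenylbicyclo[2.2.2]octa-2,5-diene, 5.5 mol%], K3PO4 (20 mol%), 1,4-dioxane/H2O 10:1, 40 °C; then evaporate, toluene, CuI (10 mol%), 1,10-phenanthroline (20 mol%), Cs2CO3 (2.5 equiv), 105 °C
Reagents that add atoms: none
Why: Proposed new method: an enantioselective relay annulation in which the enone is the four-atom partner (O1=C2–C3=C4) and boronic acid 15 a regiodefined benzyne equivalent; an aryl–rhodium species from 15 inserts the enone and hydrolysis gives ketone 16, whose caesium (Z)-enolate then undergoes copper-mediated intramolecular O-arylation at the C8a–Br bond. The closest known reaction types are the Hayashi–Miyaura asymmetric 1,4-addition of arylboronic acids to chalcones, rhodium/palladium relay sequences that follow such an addition by an intramolecular C–N or C–O coupling, and Ullmann-type enolate O-arylation to benzofurans and 4H-chromenes; joining them into an enone/2-bromoarylboronic acid annulation is the untested part. Ring C closes by attack of the enolate oxygen on the aryl carbon C8a in a six-membered mode with the new C2=C3 bond endocyclic, whereas C-arylation would need a four-membered ring. C4 is the only new stereocentre and is set by the chiral diene–rhodium catalyst, which should deliver the aryl group to the enone face on which the α-carbon is si (the ligand series that gives (S)-3-arylcyclohexanones from 2-cyclohexenone). The step needs chemoselectivity for the chalcone enone over the chromone (a vinylogous ester and a far poorer acceptor) and regiocontrol in ring A, which is fixed by the positions of boron and bromine and not by aryne electronics.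

Step 10
Reactants: 17 7,8-bis(benzyloxy)-6-{(4R)-7,8-bis(benzyloxy)-2-[4-(benzyloxy)phenyl]-4H-chromen-4-yl}-4H-chromen-4-one
Product: 20 (3R,4R)-7,8-bis(benzyloxy)-2-[4-(benzyloxy)phenyl]-4-[7,8-bis(benzyloxy)-4-oxo-4H-chromen-6-yl]-2-methoxychroman-3-yl acetate (C2 anomers), via epoxide 18 (not isolated), via hydroxy ketal 19 (not isolated)
Conditions: DMDO (1.1 equiv, acetone), CH2Cl2/MeOH 4:1, −40 to 0 °C; evaporate; Ac2O (3 equiv), pyridine, DMAP (10 mol%), CH2Cl2, rt
Reagents that add atoms: dimethyldioxirane CC1(C)OO1; methanol CO; acetic anhydride CC(=O)OC(C)=O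
Why: Dioxirane epoxidation of the electron-rich enol ether should occur on the face opposite to the pseudo-axial C4 aryl group (setting C3 with oxygen trans to ring D); the labile epoxide is solvolysed at C2 by methanol and the C3 hydroxyl is then acetylated.

Step 11
Reactants: 20 (3R,4R)-7,8-bis(benzyloxy)-2-[4-(benzyloxy)phenyl]-4-[7,8-bis(benzyloxy)-4-oxo-4H-chromen-6-yl]-2-methoxychroman-3-yl acetate
Product: 21 (2R,3R,4R)-7,8-bis(benzyloxy)-2-[4-(benzyloxy)phenyl]-4-[7,8-bis(benzyloxy)-4-oxo-4H-chromen-6-yl]chroman-3-yl acetate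
Conditions: Et3SiH (3 equiv), BF3·OEt2 (1.5 equiv), CH2Cl2, −78 to −30 °C
Reagents that add atoms: none
Why: Anchimerically assisted ionic hydrogenation: BF3 ionises the C2 ketal, the C3 acetate bridges the 2-aryl oxocarbenium ion as a dioxolanylium ion on the face of the C3 oxygen, and Et3SiH should deliver hydride to C2 from the opposite face, leaving the 2-aryl group cis to the C3 oxygen (2,3-cis-3,4-trans).

Step 12
Reactants: 21 (2R,3R,4R)-7,8-bis(benzyloxy)-2-[4-(benzyloxy)phenyl]-4-[7,8-bis(benzyloxy)-4-oxo-4H-chromen-6-yl]chroman-3-yl acetate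
Product: 22 6-{(2R,3R,4R)-7,8-bis(benzyloxy)-2-[4-(benzyloxy)phenyl]-3-hydroxychroman-4-yl}-7,8-bis(benzyloxy)-4H-chromen-4-one
Conditions: K2CO3 (0.3 equiv), MeOH/THF 1:1, 0 °C to rt; citric acid quench
Reagents that add atoms: none
Why: Base-catalysed transesterification (Zemplén type) removes the acetate; any methanol adduct of the chromone should revert on the acidic quench.

Step 13
Reactants: 22 6-{(2R,3R,4R)-7,8-bis(benzyloxy)-2-[4-(benzyloxy)phenyl]-3-hydroxychroman-4-yl}-7,8-bis(benzyloxy)-4H-chromen-4-one; 23 [4-(benzyloxy)phenyl]boronic acid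
Product: 24 (2S)-7,8-bis(benzyloxy)-2-[4-(benzyloxy)phenyl]-6-{(2R,3R,4R)-7,8-bis(benzyloxy)-2-[4-(benzyloxy)phenyl]-3-hydroxychroman-4-yl}chroman-4-one
Conditions: 23 (2 equiv), Pd(OCOCF3)2 (10 mol%), (R)-t-BuPyOx (12 mol%), NH4PF6 (30 mol%), H2O (5 equiv), ClCH2CH2Cl, 60 °C
Reagents that add atoms: none
Why: Asymmetric conjugate addition of an arylboronic acid to a chromone with a cationic divalent palladium pyridine-oxazoline catalyst; the ligand antipode is the one that gives (S)-2-arylchroman-4-ones, so C2 of ring F is catalyst-controlled.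

Step 14
Reactants: 24 (2S)-7,8-bis(benzyloxy)-2-[4-(benzyloxy)phenyl]-6-{(2R,3R,4R)-7,8-bis(benzyloxy)-2-[4-(benzyloxy)phenyl]-3-hydroxychroman-4-yl}chroman-4-one
Product: 27 (2R,3R)-7,8-bis(benzyloxy)-2-[4-(benzyloxy)phenyl]-6-{(2R,3R,4R)-7,8-bis(benzyloxy)-2-[4-(benzyloxy)phenyl]-3-hydroxychroman-4-yl}-3-hydroxychroman-4-one, via silyl enol ether 25 (not isolated), via silyloxy epoxide 26 (not isolated)
Conditions: TMSOTf (2.5 equiv), Et3N (4 equiv), CH2Cl2, 0 °C; pentane filtration; DMDO (1.2 equiv, acetone), CH2Cl2, −40 °C; citric acid, MeOH, rt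
Reagents that add atoms: dimethyldioxirane CC1(C)OO1
Why: Rubottom oxidation: soft enolisation (which also silylates the upper C3 hydroxyl) avoids alkoxide-induced opening of the flavanone, and the dioxirane should attack the enol ether face opposite to the C2 aryl group, giving the 2,3-trans dihydroflavonol.

Step 15
Reactants: 27 (2R,3R)-7,8-bis(benzyloxy)-2-[4-(benzyloxy)phenyl]-6-{(2R,3R,4R)-7,8-bis(benzyloxy)-2-[4-(benzyloxy)phenyl]-3-hydroxychroman-4-yl}-3-hydroxychroman-4-one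
Product: 28 (2R,3R)-3,7,8-trihydroxy-2-(4-hydroxyphenyl)-6-[(2R,3R,4S)-3,7,8-trihydroxy-2-(4-hydroxyphenyl)chroman-4-yl]chroman-4-one
Conditions: H2 (1 atm), Pd(OH)2/C, THF/MeOH 1:1, rt
Reagents that add atoms: none
Why: Hydrogenolysis of the six benzyl ethers; the chromanone carbonyl (a vinylogous ester) and the flavan C–O bonds are expected to survive at 1 atm.

Step 16
Reactants: 28 (2R,3R)-3,7,8-trihydroxy-2-(4-hydroxyphenyl)-6-[(2R,3R,4S)-3,7,8-trihydroxy-2-(4-hydroxyphenyl)chroman-4-yl]chroman-4-one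
Product: 29 (2R,3S,4R)-2-(4-hydroxyphenyl)-6-[(2R,3R,4S)-3,7,8-trihydroxy-2-(4-hydroxyphenyl)chroman-4-yl]chroman-3,4,7,8-tetrol [epioritin-(4β→6)-oritin-4α-ol]
Conditions: NaBH4 (6 equiv), MeOH, 0 °C; AcOH to pH 6; Sephadex LH-20
Reagents that add atoms: none
Why: Borohydride reduction of a 2,3-trans dihydroflavonol: axial hydride attack on the half-chair chromanone should give the equatorial 4-hydroxyl trans to the equatorial 3-hydroxyl (2,3-trans-3,4-trans).

**Compound list**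
1 | 1-(2,3,4-trihydroxyphenyl)ethanone | CC(=O)c1ccc(O)c(O)c1O | starting material
2 | 1-[3,4-bis(benzyloxy)-2-hydroxyphenyl]ethanone | CC(=O)c1ccc(OCc2ccccc2)c(OCc2ccccc2)c1O | intermediate
3 | 1-[3,4-bis(benzyloxy)-5-bromo-2-hydroxyphenyl]ethanone | CC(=O)c1cc(Br)c(OCc2ccccc2)c(OCc2ccccc2)c1O | intermediate
4 | (E)-1-[3,4-bis(benzyloxy)-5-bromo-2-hydroxyphenyl]-3-(dimethylamino)prop-2-en-1-one | CN(C)/C=C/C(=O)c1cc(Br)c(OCc2ccccc2)c(OCc2ccccc2)c1O | intermediate (not isolated)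
5 | 7,8-bis(benzyloxy)-6-bromo-4H-chromen-4-one | O=c1ccoc2c(OCc3ccccc3)c(OCc3ccccc3)c(Br)cc12 | intermediate
6 | 1-[4-(benzyloxy)phenyl]ethanone | CC(=O)c1ccc(OCc2ccccc2)cc1 | starting material
7 | 1-[4-(benzyloxy)phenyl]-3-(diisopropylamino)propan-1-one | CC(C)N(CCC(=O)c1ccc(OCc2ccccc2)cc1)C(C)C | intermediate (not isolated)
8 | 1-[4-(benzyloxy)phenyl]prop-2-en-1-one | C=CC(=O)c1ccc(OCc2ccccc2)cc1 | intermediate
9 | 7,8-bis(benzyloxy)-6-{(E)-3-[4-(benzyloxy)phenyl]-3-oxoprop-1-en-1-yl}-4H-chromen-4-one | O=C(/C=C/c1cc2c(occc2=O)c(OCc2ccccc2)c1OCc1ccccc1)c1ccc(OCc2ccccc2)cc1 | intermediate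
10 | 3-bromobenzene-1,2-diol | Oc1cccc(Br)c1O | starting material
11 | 1,2-bis(benzyloxy)-3-bromobenzene | Brc1cccc(OCc2ccccc2)c1OCc1ccccc1 | intermediate
12 | 1,2-bis(benzyloxy)-3-bromo-4-iodobenzene | Ic1ccc(OCc2ccccc2)c(OCc2ccccc2)c1Br | intermediate
13 | [3,4-bis(benzyloxy)-2-bromophenyl]magnesium chloride | Cl[Mg]c1ccc(OCc2ccccc2)c(OCc2ccccc2)c1Br | intermediate (not isolated)
14 | chloromagnesium [3,4-bis(benzyloxy)-2-bromophenyl]trimethoxyborate | CO[B-](OC)(OC)c1ccc(OCc2ccccc2)c(OCc2ccccc2)c1Br.[Mg+]Cl | intermediate (not isolated)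
15 | [3,4-bis(benzyloxy)-2-bromophenyl]boronic acid | OB(O)c1ccc(OCc2ccccc2)c(OCc2ccccc2)c1Br | intermediate
16 | 7,8-bis(benzyloxy)-6-{(1S)-1-[3,4-bis(benzyloxy)-2-bromophenyl]-3-[4-(benzyloxy)phenyl]-3-oxopropyl}-4H-chromen-4-one | C(c1ccccc1)Oc1ccc(C(=O)C[C@@H](c2cc3c(c(OCc4ccccc4)c2OCc2ccccc2)occc3=O)c2ccc(OCc3ccccc3)c(OCc3ccccc3)c2Br)cc1 | intermediate (not isolated)
17 | 7,8-bis(benzyloxy)-6-{(4R)-7,8-bis(benzyloxy)-2-[4-(benzyloxy)phenyl]-4H-chromen-4-yl}-4H-chromen-4-one | C(c1ccccc1)Oc1ccc(C2Oc3c(ccc(OCc4ccccc4)c3OCc3ccccc3)[C@H](c3cc4c(c(OCc5ccccc5)c3OCc3ccccc3)occc4=O)C=2)cc1 | intermediate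
18 | 6-{(2S,3R,4R)-7,8-bis(benzyloxy)-2-[4-(benzyloxy)phenyl]-2,3-epoxychroman-4-yl}-7,8-bis(benzyloxy)-4H-chromen-4-one (oxirane on the face opposite to the C4 substituent) | C(c1ccccc1)Oc1ccc([C@]23Oc4c(ccc(OCc5ccccc5)c4OCc4ccccc4)[C@H](c4cc5c(c(OCc6ccccc6)c4OCc4ccccc4)occc5=O)[C@H]2O3)cc1 | intermediate (not isolated)
19 | 6-{(3R,4R)-7,8-bis(benzyloxy)-2-[4-(benzyloxy)phenyl]-3-hydroxy-2-methoxychroman-4-yl}-7,8-bis(benzyloxy)-4H-chromen-4-one (C2 anomers) | C(c1ccccc1)Oc1ccc(C2(OC)Oc3c(ccc(OCc4ccccc4)c3OCc3ccccc3)[C@H](c3cc4c(c(OCc5ccccc5)c3OCc3ccccc3)occc4=O)[C@H]2O)cc1 | intermediate (not isolated)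
20 | (3R,4R)-7,8-bis(benzyloxy)-2-[4-(benzyloxy)phenyl]-4-[7,8-bis(benzyloxy)-4-oxo-4H-chromen-6-yl]-2-methoxychroman-3-yl acetate (C2 anomers) | C(c1ccccc1)Oc1ccc(C2(OC)Oc3c(ccc(OCc4ccccc4)c3OCc3ccccc3)[C@H](c3cc4c(c(OCc5ccccc5)c3OCc3ccccc3)occc4=O)[C@H]2OC(C)=O)cc1 | intermediate
21 | (2R,3R,4R)-7,8-bis(benzyloxy)-2-[4-(benzyloxy)phenyl]-4-[7,8-bis(benzyloxy)-4-oxo-4H-chromen-6-yl]chroman-3-yl acetate | C(c1ccccc1)Oc1ccc([C@H]2Oc3c(ccc(OCc4ccccc4)c3OCc3ccccc3)[C@H](c3cc4c(c(OCc5ccccc5)c3OCc3ccccc3)occc4=O)[C@H]2OC(C)=O)cc1 | intermediate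
22 | 6-{(2R,3R,4R)-7,8-bis(benzyloxy)-2-[4-(benzyloxy)phenyl]-3-hydroxychroman-4-yl}-7,8-bis(benzyloxy)-4H-chromen-4-one | C(c1ccccc1)Oc1ccc([C@H]2Oc3c(ccc(OCc4ccccc4)c3OCc3ccccc3)[C@H](c3cc4c(c(OCc5ccccc5)c3OCc3ccccc3)occc4=O)[C@H]2O)cc1 | intermediate
23 | [4-(benzyloxy)phenyl]boronic acid | OB(O)c1ccc(OCc2ccccc2)cc1 | starting material
24 | (2S)-7,8-bis(benzyloxy)-2-[4-(benzyloxy)phenyl]-6-{(2R,3R,4R)-7,8-bis(benzyloxy)-2-[4-(benzyloxy)phenyl]-3-hydroxychroman-4-yl}chroman-4-one | C(c1ccccc1)Oc1ccc([C@H]2Oc3c(ccc(OCc4ccccc4)c3OCc3ccccc3)[C@H](c3cc4c(c(OCc5ccccc5)c3OCc3ccccc3)O[C@H](c3ccc(OCc5ccccc5)cc3)CC4=O)[C@H]2O)cc1 | intermediate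
25 | (2S)-7,8-bis(benzyloxy)-2-[4-(benzyloxy)phenyl]-6-{(2R,3R,4R)-7,8-bis(benzyloxy)-2-[4-(benzyloxy)phenyl]-3-(trimethylsilyloxy)chroman-4-yl}-4-(trimethylsilyloxy)-2H-chromene | C(c1ccccc1)Oc1ccc([C@H]2Oc3c(ccc(OCc4ccccc4)c3OCc3ccccc3)[C@H](c3cc4c(c(OCc5ccccc5)c3OCc3ccccc3)O[C@H](c3ccc(OCc5ccccc5)cc3)C=C4O[Si](C)(C)C)[C@H]2O[Si](C)(C)C)cc1 | intermediate (not isolated)
26 | 3,4-epoxide of 25 (4-trimethylsilyloxy oxirane on the face of ring F opposite to the C2 aryl group) | C(c1ccccc1)Oc1ccc([C@H]2Oc3c(ccc(OCc4ccccc4)c3OCc3ccccc3)[C@H](c3cc4c(c(OCc5ccccc5)c3OCc3ccccc3)O[C@H](c3ccc(OCc5ccccc5)cc3)[C@H]5O[C@@]45O[Si](C)(C)C)[C@H]2O[Si](C)(C)C)cc1 | intermediate (not isolated)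
27 | (2R,3R)-7,8-bis(benzyloxy)-2-[4-(benzyloxy)phenyl]-6-{(2R,3R,4R)-7,8-bis(benzyloxy)-2-[4-(benzyloxy)phenyl]-3-hydroxychroman-4-yl}-3-hydroxychroman-4-one | C(c1ccccc1)Oc1ccc([C@H]2Oc3c(ccc(OCc4ccccc4)c3OCc3ccccc3)[C@H](c3cc4c(c(OCc5ccccc5)c3OCc3ccccc3)O[C@H](c3ccc(OCc5ccccc5)cc3)[C@@H](O)C4=O)[C@H]2O)cc1 | intermediate
28 | (2R,3R)-3,7,8-trihydroxy-2-(4-hydroxyphenyl)-6-[(2R,3R,4S)-3,7,8-trihydroxy-2-(4-hydroxyphenyl)chroman-4-yl]chroman-4-one | Oc1ccc([C@H]2Oc3c(ccc(O)c3O)[C@H](c3cc4c(c(O)c3O)O[C@H](c3ccc(O)cc3)[C@@H](O)C4=O)[C@H]2O)cc1 | intermediate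
29 | (2R,3S,4R)-2-(4-hydroxyphenyl)-6-[(2R,3R,4S)-3,7,8-trihydroxy-2-(4-hydroxyphenyl)chroman-4-yl]chroman-3,4,7,8-tetrol | Oc1ccc([C@H]2Oc3c(ccc(O)c3O)[C@H](c3cc4c(c(O)c3O)O[C@H](c3ccc(O)cc3)[C@@H](O)[C@@H]4O)[C@H]2O)cc1 | target

**Step count and risks**
Total step count: 16. Longest linear sequence: 12 steps (1, 2, 3, 5, 9, 10, 11, 12, 13, 14, 15, 16).

Steps most likely to fail:

1. Step 9 (proposed new method). Protodeboronation of the ortho-bromo boronic acid may outrun insertion into the congested enone, or the copper-mediated closure may stall or hydrodebrominate in the crude rhodium mixture. Fallback with known chemistry: from 9 and 15 the rhodium-catalysed addition is run alone and ketone 16 is isolated. Miyaura borylation of its C–Br bond (B2pin2, PdCl2(dppf), KOAc, dioxane, 90 °C) should give the aryl pinacol boronate F1. N-oxide oxidation (Me3NO, THF, rt) should give the phenol F2, which exists in equilibrium with its cyclic hemiketal. Acid-catalysed cyclodehydration (TsOH cat., toluene, 4 Å sieves) then returns to the route at 17.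

2. Step 11. Hydride delivery without acetate participation, or loss of H3 from the oxocarbenium ion to an enol acetate, would erode the facial selectivity at C2. Fallback: from 17, dihydroxylation anti to the C4 aryl (OsO4 cat., NMO, acetone/H2O) should give the α-hydroxy ketone F3, the open form of the hemiketal. Chelation-controlled reduction (Zn(BH4)2, Et2O, −20 °C) should give the anti-1,2-diol F4. Mitsunobu cyclisation of the ring-A phenol onto the benzylic carbinol with inversion (PPh3, DIAD, THF, 0 °C) then closes ring C as the 2,3-cis isomer and comes back at 22, bypassing 20 and 21.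

3. Step 13. The electron-rich chromone, flanked at C6 and C8, may convert poorly in the palladium-catalysed aryl transfer. Fallback: from 22, TMSOTf (2.2 equiv) with 2,6-lutidine should give the 4-silyloxybenzopyrylium triflate F5, silylated also at the upper C3 oxygen. 4-(Benzyloxy)phenylmagnesium bromide (THF, −78 °C) adds at C2 of ring F without facial control and gives 25 together with its ring-F C2 epimer F6. This mixture re-enters the route at 25 and is taken through step 14, after which the lower-unit (2S,3S) diastereomer F7 is removed by chromatography from 27.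

**Further compounds**
F1 | step 9 | 7,8-bis(benzyloxy)-6-{(1R)-1-[3,4-bis(benzyloxy)-2-(4,4,5,5-tetramethyl-1,3,2-dioxaborolan-2-yl)phenyl]-3-[4-(benzyloxy)phenyl]-3-oxopropyl}-4H-chromen-4-one | C(c1ccccc1)Oc1ccc(C(=O)C[C@@H](c2cc3c(c(OCc4ccccc4)c2OCc2ccccc2)occc3=O)c2ccc(OCc3ccccc3)c(OCc3ccccc3)c2B2OC(C)(C)C(C)(C)O2)cc1
F2 | step 9 | 7,8-bis(benzyloxy)-6-{(1R)-1-[3,4-bis(benzyloxy)-2-hydroxyphenyl]-3-[4-(benzyloxy)phenyl]-3-oxopropyl}-4H-chromen-4-one | C(c1ccccc1)Oc1ccc(C(=O)C[C@@H](c2cc3c(c(OCc4ccccc4)c2OCc2ccccc2)occc3=O)c2ccc(OCc3ccccc3)c(OCc3ccccc3)c2O)cc1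
F3 | step 11 | 7,8-bis(benzyloxy)-6-{(1R,2R)-1-[3,4-bis(benzyloxy)-2-hydroxyphenyl]-3-[4-(benzyloxy)phenyl]-2-hydroxy-3-oxopropyl}-4H-chromen-4-one | C(c1ccccc1)Oc1ccc(C(=O)[C@H](O)[C@@H](c2cc3c(c(OCc4ccccc4)c2OCc2ccccc2)occc3=O)c2ccc(OCc3ccccc3)c(OCc3ccccc3)c2O)cc1
F4 | step 11 | 7,8-bis(benzyloxy)-6-{(1R,2R,3S)-1-[3,4-bis(benzyloxy)-2-hydroxyphenyl]-3-[4-(benzyloxy)phenyl]-2,3-dihydroxypropyl}-4H-chromen-4-one | C(c1ccccc1)Oc1ccc([C@H](O)[C@H](O)[C@@H](c2cc3c(c(OCc4ccccc4)c2OCc2ccccc2)occc3=O)c2ccc(OCc3ccccc3)c(OCc3ccccc3)c2O)cc1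
F5 | step 13 | 7,8-bis(benzyloxy)-6-{(2R,3R,4R)-7,8-bis(benzyloxy)-2-[4-(benzyloxy)phenyl]-3-(trimethylsilyloxy)chroman-4-yl}-4-(trimethylsilyloxy)chromenylium trifluoromethanesulfonate | C(c1ccccc1)Oc1ccc([C@H]2Oc3c(ccc(OCc4ccccc4)c3OCc3ccccc3)[C@H](c3cc4c(c(OCc5ccccc5)c3OCc3ccccc3)[o+]ccc4O[Si](C)(C)C)[C@H]2O[Si](C)(C)C)cc1.[O-]S(=O)(=O)C(F)(F)F
F6 | step 13 | (2R)-epimer of 25 at C2 of ring F | C(c1ccccc1)Oc1ccc([C@H]2Oc3c(ccc(OCc4ccccc4)c3OCc3ccccc3)[C@H](c3cc4c(c(OCc5ccccc5)c3OCc3ccccc3)O[C@@H](c3ccc(OCc5ccccc5)cc3)C=C4O[Si](C)(C)C)[C@H]2O[Si](C)(C)C)cc1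
F7 | step 13 | (2S,3S)-diastereomer of 27 in ring F | C(c1ccccc1)Oc1ccc([C@H]2Oc3c(ccc(OCc4ccccc4)c3OCc3ccccc3)[C@H](c3cc4c(c(OCc5ccccc5)c3OCc3ccccc3)O[C@@H](c3ccc(OCc5ccccc5)cc3)[C@H](O)C4=O)[C@H]2O)cc1
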